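**Overview**

1. The retrosynthesis first removes the C8 angelate (acyl–O bond) and the C12 carbonyl oxygen. It then cuts C7–C11 and C8–O together, back to a C6 propargyl ether on an E C7=C8 alkene, and saturates C2=C3.
2. The strategic cut breaks C9–C10 and O–C10 and re-forms O–C7. This folds the ten-membered carbocycle back into a 2-vinyltetrahydropyran whose C3 arm ends in a methyl diazoketone. C2–C3, C4–C15 and C7–C8 then lead back to an Achmatowicz pyranone made from furfural and vinylmagnesium bromide.
3. The enabling feature is the oxygen bridge between C3 and C10. Inside the ten-membered ring (an 11-oxabicyclo[6.2.1]undecane) it closes the five-membered ring O–C10–C1–C2–C3. C10 is quaternary (C14 methyl, O, C9 methylene) and adjacent to the C1 ketone, which is what remains when an ether oxygen traps a keto carbenoid at C10 and passes on its allyl group through the terminus C9.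
4. Forward ring order: furan, pyranone, tetrahydropyran, then in one step the bridging tetrahydrofuranone and the ten-membered carbocycle, then the furanone, the methylenetetrahydrofuran and finally the lactone.
5. Stereochemistry: one resolved carbinol (future C7) sets C3 (trans C-glycosylation), C3 sets C4 (anti conjugate addition), and C7 sets C6 (hydride anti to vinyl, then Mitsunobu inversion). C3 sets C10 in the [2,3] shift. C3 and C7 then become sp2, and C7 and C8 are set by anti addition across the E alkene, steered by C6.

Key step: step 14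

Remark: the germacrane numbering of the target is used for every intermediate (C1 ketone, C2=C3, C4 bearing C15, C6 lactone carbinol, C7, C8 angelate carbinol, C9, C10 quaternary, C11–C13 methylene lactone, C14 methyl). The anomeric centre of 5 and 6 is taken as a mixture, which has no consequence because it becomes planar in step 5.

**Step 1**
Reactants: 1 furfural; 2 vinylmagnesium bromide
Product: 3 rac-1-(furan-2-yl)prop-2-en-1-ol
Conditions: THF, 0 °C; then H2O
Reagents that add atoms: none
Why: Grignard 1,2-addition to the aldehyde joins C7 to C8 and should give the racemic furyl allyl carbinol, with no stereocontrol sought at this stage.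

**Step 2**
Reactants: 3 rac-1-(furan-2-yl)prop-2-en-1-ol
Product: 4 (S)-1-(furan-2-yl)prop-2-en-1-ol
Conditions: Candida antarctica lipase B (immobilised), vinyl acetate, MTBE, 30 °C, stopped just past half conversion
Reagents that add atoms: none
Why: In this lipase kinetic resolution by irreversible transesterification, the usual enantiopreference for secondary alcohols (furyl large, vinyl medium) acylates the R carbinol and leaves the S alcohol, whose carbinol carbon is the future C7 and the only stereocentre brought in from outside.

**Step 3**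
Reactants: 4 (S)-1-(furan-2-yl)prop-2-en-1-ol
Product: 5 (2S)-6-hydroxy-2-vinyl-2H-pyran-3(6H)-one (both anomers)
Conditions: NBS, NaHCO3, THF/H2O, 0 °C
Reagents that add atoms: water, O
Why: In the Achmatowicz rearrangement the electron-rich furan is oxidised faster than the monosubstituted alkene, and lactol closure through the carbinol oxygen leaves the C7–O stereocentre untouched.

**Step 4**
Reactants: 5 (2S)-6-hydroxy-2-vinyl-2H-pyran-3(6H)-one
Product: 6 (6S)-5-oxo-6-vinyl-5,6-dihydro-2H-pyran-2-yl acetate (both anomers)
Conditions: Ac2O, pyridine, CH2Cl2, 0 °C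
Reagents that add atoms: acetic anhydride, CC(=O)OC(C)=O
Why: O-acylation turns the lactol into an ionisable anomeric acetate, and the weak base and low temperature spare the doubly activated H7.

**Step 5**
Reactants: 6 anomeric acetate; 7 1-(tert-butyldimethylsilyloxy)-1-methoxyethene
Product: 8 methyl 2-[(2S,6S)-5-oxo-6-vinyl-5,6-dihydro-2H-pyran-2-yl]acetate (2,6-trans)
Conditions: BF3·OEt2, CH2Cl2, −78 °C
Reagents that add atoms: none
Why: In this Lewis-acid C-glycosylation (Mukaiyama-type addition of a silyl ketene acetal to the cyclic oxocarbenium ion) the nucleophile should enter on the face opposite the C7 vinyl group, which sets C3 trans to C7 across the ring oxygen under fully non-basic conditions.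

**Step 6**
Reactants: 8 2,6-trans enone ester; 9 (chloromethyl)(isopropoxy)dimethylsilane
Product: 11 (3S,4R,7S) tetrahydropyran-3-one carrying CH2SiMe2(O-i-Pr) at C4 anti to the C3 acetate arm, via silylmethyl Grignard reagent 10 (not isolated)
Conditions: 9, Mg, THF, reflux; then CuI (10 mol %), THF, −78 °C, add 8; then H2O (pH 7 buffer), −78 °C
Reagents that add atoms: magnesium, [Mg] (stays only in 10)
Why: In this conjugate addition of a hydroxymethyl-anion equivalent catalysed by monovalent copper, the nucleophile enters C4 anti to the neighbouring C3 substituent, as with 4-substituted cyclohexenones, and the ester survives at −78 °C.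

**Step 7**
Reactants: 11 C4 silylmethyl ketone
Product: 13 (3S,4S,6S,7S) C6,C15 diol with the C6 hydroxyl cis to the vinyl group, via C6 carbinol silane 12 (not isolated)
Conditions: LiBH(s-Bu)3, THF, −78 °C; then MeOH, KF, KHCO3, 30% H2O2, 0 °C to rt
Reagents that add atoms: hydrogen peroxide, OO
Why: In this bulky-hydride reduction followed in the same flask by Tamao–Fleming oxidation, hydride should reach C6 from the face away from the axial C7 vinyl group (or away from the axial C4 arm in the other chair), so the hydroxyl ends cis to vinyl and awaits inversion, while reducing first removes the base-sensitive α-vinyl ketone before the basic peroxide converts C15–Si into C15–OH.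

**Step 8**
Reactants: 13 C6,C15 diol
Product: 14 C15 tert-butyldiphenylsilyl ether with free 6S alcohol
Conditions: TBDPSCl, imidazole, CH2Cl2, 0 °C
Reagents that add atoms: tert-butyldiphenylsilyl chloride, CC(C)(C)[Si](Cl)(c1ccccc1)c1ccccc1
Why: The bulky chlorosilane silylates the primary alcohol selectively, and prompt protection also stops the C15 hydroxyl from closing a δ-lactone on the ester.

**Step 9**
Reactants: 14 6S alcohol
Product: 15 6R 4-nitrobenzoate
Conditions: 4-O2NC6H4CO2H, PPh3, DIAD, toluene, 0 °C to rt
Reagents that add atoms: 4-nitrobenzoic acid, OC(=O)c1ccc(cc1)[N+](=O)[O-]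
Why: In the Mitsunobu reaction, SN2 displacement of the equatorial alkoxyphosphonium group inverts C6 to the R configuration of the target (oxygen trans to vinyl, cis to the C3 arm), and an equatorial leaving group has no antiperiplanar hydrogen for elimination.

**Step 10**
Reactants: 15 6R 4-nitrobenzoate
Product: 16 6R alcohol
Conditions: K2CO3 (cat.), MeOH, 0 °C to rt
Reagents that add atoms: none
Why: Base-catalysed transesterification removes the activated aryl ester, exchange at the methyl ester is degenerate in methanol, and the C6–O bond is not touched.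

**Step 11**
Reactants: 16 6R alcohol
Product: 17 (3S,4S,6R,7S) methyl ester with C6 OTBS and C15 OTBDPS
Conditions: TBSOTf, 2,6-lutidine, CH2Cl2, −78 to 0 °C
Reagents that add atoms: tert-butyldimethylsilyl triflate, CC(C)(C)[Si](C)(C)OS(=O)(=O)C(F)(F)F
Why: The silyl triflate is reactive enough for the hindered secondary alcohol, and TBS can later be removed in the presence of TBDPS.

**Step 12**
Reactants: 17 methyl ester
Product: 18 carboxylic acid
Conditions: LiOH, THF/MeOH/H2O, rt; dilute HCl to pH 4, 0 °C
Reagents that add atoms: lithium hydroxide, [Li+].[OH-]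
Why: Saponification of an unhindered methyl ester should leave both silyl ethers and all four stereocentres unaffected.

**Step 13**
Reactants: 18 carboxylic acid; 19 N-ethyl-N-nitrosourea
Product: 22 2-vinyltetrahydropyranyl methyl diazoketone, via mixed carbonic anhydride 20 (not isolated), via diazoethane 21 (not isolated)
Conditions: i-BuOCOCl, Et3N, Et2O, −20 °C, filter; CH3CHN2 in Et2O (from 19, aq KOH, Et2O, 0 °C), 0 °C to rt
Reagents that add atoms: isobutyl chloroformate, CC(C)COC(=O)Cl (stays only in 20)
Why: Acylation of a diazoalkane by a mixed anhydride (the first stage of the Arndt–Eistert protocol) brings in C10 with its C14 methyl under conditions too mild for retro-oxa-Michael opening of the β-alkoxy acyl unit.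

**Step 14**
Reactants: 22 methyl diazoketone
Product: 24 (3S,4S,6R,10S,7E)-11-oxabicyclo[6.2.1]undec-5-en-9-one core with C6 OTBS and C15 OTBDPS, via bicyclic oxonium ylide 23 (not isolated)
Conditions: Cu(CF3COCHCOCF3)2 (5 mol %), CH2Cl2, reflux, slow addition of 22
Reagents that add atoms: none
Why: Cu(CF3COCHCOCF3)2 (divalent copper) strips N2 from 22, and the electrophilic carbenoid at C10 is trapped by a lone pair of the ring oxygen, which sits gamma to it, in a five-membered closure (new O–C10 bond, ring O–C10–C1–C2–C3) that gives oxonium ylide 23. In 23 the ylide carbon C10 bonds to the vinyl terminus C9 through a five-centre envelope while the allylic O–C7 bond breaks, so the ten-membered carbocycle C1–C10 is closed by a [2,3]-sigmatropic ring expansion of the six-membered ether (new C9–C10 bond) and not by an end-to-end macrocyclisation. The closest known reaction type is the copper- or rhodium-catalysed oxonium ylide formation/[2,3] rearrangement of 2-vinyltetrahydropyranyl diazoketones to 11-oxabicyclo[6.2.1]undecenones, extended here only from a CHN2 to a C(CH3)N2 terminus. C10 is the one new stereocentre and is controlled by C3, because the allyl group migrates suprafacially to the face of the five-membered ring on which O–C7 stood, and only the ylide whose two rings are cis-fused (C7 and C4 on the same face) leads to a six-atom bridge spanning C3 and C10 on one face, which puts C9 cis to C4 and C14 cis to H3 (10S). The E geometry comes from the 2,6-trans substitution: the cis-fused ylide is productive only in the chair with the C3 and C4 arms axial and the vinyl and OTBS groups equatorial, where C10 lies gauche to the vinyl group and C9 reaches it only in the rotamer with C9 syn to H7 and anti to C6, whereas the other chair holds vinyl and C10 antiperiplanar and a trans-fused ylide could only give an unattainable in,out bicycle. The step also needs oxygen capture to outrun the 1,2-hydride shift from C14 (enone), C–H insertion and cyclopropanation, which the five-membered proximity of the ether oxygen, the electron-poor copper catalyst and slow addition at high dilution are chosen to secure.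

**Step 15**
Reactants: 24 bridged ketone
Product: 25 C1 trimethylsilyl enol ether (C1=C2)
Conditions: LiN(SiMe3)2, TMSCl, THF, −78 °C
Reagents that add atoms: chlorotrimethylsilane, C[Si](C)(C)Cl
Why: Kinetic enolisation and O-silylation can only go toward C2 because C10 is quaternary, and the five-membered ring holds the C3–O bond orthogonal to the enolate so that β-elimination is held back.

**Step 16**
Reactants: 25 silyl enol ether
Product: 26 bridged 3(2H)-furanone (C2=C3) with E C7=C8
Conditions: Pd(OAc)2 (1.1 equiv), MeCN, rt
Reagents that add atoms: none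
Why: In the Saegusa–Ito oxidation divalent palladium binds C2 on the open face shared by H3 and C14, and syn β-hydride elimination of H3 gives the bridgehead enone, which this large bicycle tolerates, erasing the C3 stereocentre after it has done its work.

**Step 17**
Reactants: 26 bis-silyl ether
Product: 27 C6 allylic alcohol (C15 OTBDPS kept)
Conditions: camphorsulfonic acid (cat.), MeOH/CH2Cl2, 0 °C
Reagents that add atoms: none
Why: Acid-catalysed methanolysis cleaves the secondary TBS ether well before the far more acid-stable TBDPS ether, and the vinylogous ester tolerates mild acid.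

**Step 18**
Reactants: 27 C6 allylic alcohol; 28 propargyl bromide
Product: 29 C6 propargyl ether (1,6-enyne)
Conditions: Ag2O, 4 Å molecular sieves, CH2Cl2, dark, rt to 40 °C
Reagents that add atoms: none
Why: Silver-oxide-promoted Williamson-type etherification works without strong base, so the vinylogously acidic H4 and with it the C4 configuration are not put at risk.

**Step 19**
Reactants: 29 1,6-enyne
Product: 30 trans-fused 3-methylenetetrahydrofuran with free C8 hydroxyl (target configuration at C6, C7 and C8)
Conditions: Ph3PAuCl (5 mol %), AgSbF6 (5 mol %), 1,4-dioxane/H2O, rt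
Reagents that add atoms: water, O
Why: In this enyne hydroxycyclisation with cationic monovalent gold, C7 attacks the internal alkyne carbon 5-exo-dig and water opens the cyclopropyl gold carbene at C8 anti to the new C7–C11 bond, so the E geometry fixes C7 relative to C8, and delivery of C11 from the C6 oxygen in the rotamer with H6 eclipsing the alkene gives the trans ring fusion.

**Step 20**
Reactants: 30 C8 alcohol; 31 angelic acid
Product: 33 C8 angelate, via angelic trichlorobenzoic anhydride 32 (not isolated)
Conditions: 2,4,6-Cl3C6H2COCl, Et3N, toluene, rt; then 30, toluene, 75 °C, no DMAP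
Reagents that add atoms: 2,4,6-trichlorobenzoyl chloride, O=C(Cl)c1c(Cl)cc(Cl)cc1Cl (stays only in 32)
Why: Yamaguchi esterification run without a nucleophilic catalyst avoids the conjugate addition–elimination that turns angelate into tiglate, and C8 keeps its configuration because its C–O bond is not broken.

**Step 21**
Reactants: 33 C8 angelate
Product: 34 α-methylene-γ-butyrolactone (C15 OTBDPS)
Conditions: CrO3, 3,5-dimethylpyrazole, CH2Cl2, −20 °C
Reagents that add atoms: chromium trioxide, O=[Cr](=O)=O
Why: In this allylic oxidation by the complex of hexavalent chromium with dimethylpyrazole, the C12 methylene is both allylic and α to oxygen, hence the most easily oxidised C–H site, a known way from 3-methylenetetrahydrofurans to α-methylene lactones.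

**Step 22**
Reactants: 34 silyl-protected lactone
Product: 35 target CNP0108636.1
Conditions: HF·pyridine, THF, 0 °C to rt
Reagents that add atoms: none
Why: Fluoride-driven desilylation in a slightly acidic medium frees C15–OH without adding to the methylene lactone, isomerising the angelate or epimerising C4.

**Compound list**

| No. | Name | SMILES | Role |
|---|---|---|---|
| 1 | furfural | O=Cc1ccco1 | starting material |
| 2 | vinylmagnesium bromide | C=C[Mg]Br | starting material |
| 3 | rac-1-(furan-2-yl)prop-2-en-1-ol | OC(c1ccco1)C=C | intermediate |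
| 4 | (S)-1-(furan-2-yl)prop-2-en-1-ol | O[C@H](c1ccco1)C=C | intermediate |
| 5 | (2S)-6-hydroxy-2-vinyl-2H-pyran-3(6H)-one, both anomers | O=C1C=CC(O)O[C@H]1C=C | intermediate |
| 6 | (6S)-5-oxo-6-vinyl-5,6-dihydro-2H-pyran-2-yl acetate, both anomers | O=C1C=CC(OC(C)=O)O[C@H]1C=C | intermediate |
| 7 | 1-(tert-butyldimethylsilyloxy)-1-methoxyethene | C=C(OC)O[Si](C)(C)C(C)(C)C | starting material |
| 8 | methyl 2-[(2S,6S)-5-oxo-6-vinyl-5,6-dihydro-2H-pyran-2-yl]acetate, 2,6-trans | O=C1C=C[C@H](CC(=O)OC)O[C@H]1C=C | intermediate |
| 9 | (chloromethyl)(isopropoxy)dimethylsilane | ClC[Si](C)(C)OC(C)C | starting material |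
| 10 | (isopropoxydimethylsilyl)methylmagnesium chloride | CC(C)O[Si](C)(C)C[Mg]Cl | intermediate |
| 11 | (3S,4R,7S) C6 ketone, C4 silylmethyl anti to the C3 arm, vinyl trans to the C3 arm | O=C1C[C@@H](C[Si](C)(C)OC(C)C)[C@H](CC(=O)OC)O[C@H]1C=C | intermediate |
| 12 | (3S,4R,6S,7S) C6 carbinol silane, OH cis to vinyl | O[C@H]1C[C@@H](C[Si](C)(C)OC(C)C)[C@H](CC(=O)OC)O[C@H]1C=C | intermediate |
| 13 | (3S,4S,6S,7S) C6,C15 diol | O[C@H]1C[C@@H](CO)[C@H](CC(=O)OC)O[C@H]1C=C | intermediate |
| 14 | C15 OTBDPS, free 6S alcohol | O[C@H]1C[C@@H](CO[Si](c2ccccc2)(c2ccccc2)C(C)(C)C)[C@H](CC(=O)OC)O[C@H]1C=C | intermediate |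
| 15 | 6R 4-nitrobenzoate | O=C(O[C@@H]1C[C@@H](CO[Si](c2ccccc2)(c2ccccc2)C(C)(C)C)[C@H](CC(=O)OC)O[C@H]1C=C)c1ccc(cc1)[N+](=O)[O-] | intermediate |
| 16 | 6R alcohol, OH trans to vinyl | O[C@@H]1C[C@@H](CO[Si](c2ccccc2)(c2ccccc2)C(C)(C)C)[C@H](CC(=O)OC)O[C@H]1C=C | intermediate |
| 17 | (3S,4S,6R,7S) methyl ester, C6 OTBS, C15 OTBDPS | CC(C)(C)[Si](C)(C)O[C@@H]1C[C@@H](CO[Si](c2ccccc2)(c2ccccc2)C(C)(C)C)[C@H](CC(=O)OC)O[C@H]1C=C | intermediate |
| 18 | corresponding carboxylic acid | CC(C)(C)[Si](C)(C)O[C@@H]1C[C@@H](CO[Si](c2ccccc2)(c2ccccc2)C(C)(C)C)[C@H](CC(=O)O)O[C@H]1C=C | intermediate |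
| 19 | N-ethyl-N-nitrosourea | CCN(N=O)C(N)=O | starting material |
| 20 | isobutyl carbonic mixed anhydride of 18 | CC(C)(C)[Si](C)(C)O[C@@H]1C[C@@H](CO[Si](c2ccccc2)(c2ccccc2)C(C)(C)C)[C@H](CC(=O)OC(=O)OCC(C)C)O[C@H]1C=C | intermediate |
| 21 | diazoethane | CC=[N+]=[N-] | intermediate |
| 22 | 2-vinyltetrahydropyranyl methyl diazoketone | CC(C)(C)[Si](C)(C)O[C@@H]1C[C@@H](CO[Si](c2ccccc2)(c2ccccc2)C(C)(C)C)[C@H](CC(=O)C(C)=[N+]=[N-])O[C@H]1C=C | intermediate |
| 23 | cis-fused bicyclic oxonium ylide (O bonded to C3, C7 and C10) | CC(C)(C)[Si](C)(C)O[C@@H]1C[C@@H](CO[Si](c2ccccc2)(c2ccccc2)C(C)(C)C)[C@@H]2CC(=O)[C-](C)[O+]2[C@H]1C=C | intermediate |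
| 24 | (3S,4S,6R,10S,7E) bridged ketone, 11-oxabicyclo[6.2.1]undec-5-en-9-one core | C1[C@@H](CO[Si](c3ccccc3)(c3ccccc3)C(C)(C)C)[C@@H]2CC(=O)[C@](C)(C/C=C/[C@@H]1O[Si](C)(C)C(C)(C)C)O2 | intermediate |
| 25 | C1 trimethylsilyl enol ether | C1[C@@H](CO[Si](c3ccccc3)(c3ccccc3)C(C)(C)C)[C@@H]2C=C(O[Si](C)(C)C)[C@](C)(C/C=C/[C@@H]1O[Si](C)(C)C(C)(C)C)O2 | intermediate |
| 26 | (4S,6R,10S,7E) bridged 3(2H)-furanone | C1[C@@H](CO[Si](c3ccccc3)(c3ccccc3)C(C)(C)C)C2=CC(=O)[C@](C)(C/C=C/[C@@H]1O[Si](C)(C)C(C)(C)C)O2 | intermediate |
| 27 | C6 allylic alcohol | C1[C@@H](CO[Si](c3ccccc3)(c3ccccc3)C(C)(C)C)C2=CC(=O)[C@](C)(C/C=C/[C@@H]1O)O2 | intermediate |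
| 28 | propargyl bromide | C#CCBr | starting material |
| 29 | C6 propargyl ether | C1[C@@H](CO[Si](c3ccccc3)(c3ccccc3)C(C)(C)C)C2=CC(=O)[C@](C)(C/C=C/[C@@H]1OCC#C)O2 | intermediate |
| 30 | trans-fused 3-methylenetetrahydrofuran, free 8R hydroxyl | C=C1CO[C@@H]2C[C@@H](CO[Si](c4ccccc4)(c4ccccc4)C(C)(C)C)C3=CC(=O)[C@](C)(C[C@@H](O)[C@@H]12)O3 | intermediate |
| 31 | angelic acid, (Z)-2-methylbut-2-enoic acid | C/C=C(/C)C(=O)O | starting material |
| 32 | angelic 2,4,6-trichlorobenzoic anhydride | C/C=C(/C)C(=O)OC(=O)c1c(Cl)cc(Cl)cc1Cl | intermediate |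
| 33 | C8 angelate | C=C1CO[C@@H]2C[C@@H](CO[Si](c4ccccc4)(c4ccccc4)C(C)(C)C)C3=CC(=O)[C@](C)(C[C@@H](OC(=O)/C(C)=C\C)[C@@H]12)O3 | intermediate |
| 34 | α-methylene lactone, C15 OTBDPS | C=C1C(=O)O[C@@H]2C[C@@H](CO[Si](c4ccccc4)(c4ccccc4)C(C)(C)C)C3=CC(=O)[C@](C)(C[C@@H](OC(=O)/C(C)=C\C)[C@@H]12)O3 | intermediate |
| 35 | CNP0108636.1, (4S,6R,7S,8R,10S) | C=C1C(=O)O[C@@H]2C[C@@H](CO)C3=CC(=O)[C@](C)(C[C@@H](OC(=O)/C(C)=C\C)[C@@H]12)O3 | target |

**Step count**

- Total steps: 22.
- Longest linear sequence: 22 steps, from furfural 1. All other building blocks are bought and enter directly.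

**Steps most likely to fail**

**Step 19 (gold hydroxycyclisation).**
- Water has to reach C8 on the side of the alkene that faces the interior of the medium ring, next to the quaternary C10.
- If this capture is slow, hydration of the alkyne, skeletal rearrangement of the gold carbene or transannular capture by the furanone C2=C3 may take over.

**Step 14 (key step).**
- Migration of a C14 hydrogen to the carbenoid carbon may outrun capture by the ether oxygen, or the ylide may leak into a 1,2-shift.
- The fallback sets out from 18 and returns at 24. It keeps the same bond formations but uses a carbenoid that has no migratable hydrogen.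
- Carbonyldiimidazole and Mg(O2CCH2CO2Me)2 (Masamune–Brooks homologation) convert 18 into the β-keto ester F1.
- Diazo transfer with 4-acetamidobenzenesulfonyl azide and Et3N gives the diazo keto ester F2.
- Rh2(OAc)4 (divalent rhodium) in refluxing CH2Cl2 brings about the same ylide formation and [2,3] shift to the C10 carbomethoxy ketone F3.
- LiAlH4 reduces ketone and ester to the C1,C14 diol F4.
- I2, PPh3 and imidazole (Appel-type) convert the primary alcohol into the C14 iodide F5.
- Bu3SnH/AIBN removes the iodine to leave the C14 methyl carbinol F6, and Dess–Martin oxidation at C1 gives 24.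

**Step 7 (ketone reduction).**
- Facial selectivity of hydride delivery may be poor because two chair forms of the ketone lie close in energy.
- The basic borohydride may also enolise toward C7 and move the vinyl double bond into conjugation.
- The fallback sets out from 11 and returns at 16. It replaces steric control plus inversion by internal delivery under acidic conditions.
- Buffered Tamao–Fleming oxidation of 11 (H2O2, KF, KHCO3, 0 °C) gives the C15 hydroxy ketone F7.
- Me4NBH(OAc)3 in MeCN/AcOH at −20 °C binds the C15 hydroxyl and passes hydride to C6 from the face that carries the C4 arm (Saksena–Evans reduction), which should give the 6R diol F8 directly.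
- Selective silylation of the primary alcohol with TBDPSCl and imidazole gives 16, so that steps 8 to 10 are no longer needed.

**Further compounds**

F1 | step 14 | β-keto ester | CC(C)(C)[Si](C)(C)O[C@@H]1C[C@@H](CO[Si](c2ccccc2)(c2ccccc2)C(C)(C)C)[C@H](CC(=O)CC(=O)OC)O[C@H]1C=C
F2 | step 14 | diazo keto ester | CC(C)(C)[Si](C)(C)O[C@@H]1C[C@@H](CO[Si](c2ccccc2)(c2ccccc2)C(C)(C)C)[C@H](CC(=O)C(=[N+]=[N-])C(=O)OC)O[C@H]1C=C
F3 | step 14 | C10 carbomethoxy ketone | C1[C@@H](CO[Si](c3ccccc3)(c3ccccc3)C(C)(C)C)[C@@H]2CC(=O)[C@](C(=O)OC)(C/C=C/[C@@H]1O[Si](C)(C)C(C)(C)C)O2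
F4 | step 14 | C1,C14 diol (either C1 epimer) | C1[C@@H](CO[Si](c3ccccc3)(c3ccccc3)C(C)(C)C)[C@@H]2CC(O)[C@](CO)(C/C=C/[C@@H]1O[Si](C)(C)C(C)(C)C)O2
F5 | step 14 | C14 iodide | C1[C@@H](CO[Si](c3ccccc3)(c3ccccc3)C(C)(C)C)[C@@H]2CC(O)[C@](CI)(C/C=C/[C@@H]1O[Si](C)(C)C(C)(C)C)O2
F6 | step 14 | C14 methyl carbinol | C1[C@@H](CO[Si](c3ccccc3)(c3ccccc3)C(C)(C)C)[C@@H]2CC(O)[C@](C)(C/C=C/[C@@H]1O[Si](C)(C)C(C)(C)C)O2
F7 | step 7 | C15 hydroxy ketone | O=C1C[C@@H](CO)[C@H](CC(=O)OC)O[C@H]1C=C
F8 | step 7 | 6R diol | O[C@@H]1C[C@@H](CO)[C@H](CC(=O)OC)O[C@H]1C=C
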